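## The problem

CNP0382739.1 (40) is an eremophilane: a trans-fused decalin in which ring A (C1–C5, C10) carries the acyloxy group at C3, the secondary methyl at C4 and the angular methyl at C5, and ring B (C5–C10) carries the isopropenyl group at C7 and a cis-diol at C8/C9. Seven stereocentres sit on the bicycle (3R,4R,5R,7S,8R,9S,10R) and an eighth, (R), in the (Z)-4-acyloxyhex-2-enoate chain, whose second acyl group is an angelate. With the C5 methyl axial (β) and the C10 hydrogen axial (α), the substituents at C3, C4, C7 and C9 are all equatorial and only the C8 hydroxyl is axial. Hence C4 and C7, each next to a carbonyl group at some stage, can be left to thermodynamic control and the C3 carbinol is the more stable epimer, so the real stereochemical tasks are the quaternary C5, the ring fusion at C10 and the C8/C9 diol relative to them. The fragile parts are the Z-enoate with its allylic acyloxy group (Z/E isomerisation; butenolide formation once the γ-oxygen is free), the angelate (drift to tiglate), the isopropenyl group (hydrogenation, acid) and the diol, so the side chain must be attached last and under mild conditions. The structural opening is the unsubstituted C1–C2 ethylene of ring A between C10 and the oxygenated C3: deleting C2 leaves a cyclopentanone (C3 carbonyl between C1H2 and C4H–CH3) fused to ring B, which is an enyne-carbonylation product, and C2 can be put back by a one-carbon insertion in which the less substituted C1 migrates.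

## Retrosynthesis

**Ester at C3 (40 ⇒ 39 ⇒ 30 + 37).** The acetonide 39 is the last protected form. Cutting the C3–O acyl bond gives the equatorial 3α-alcohol 30 and the complete side-chain acid 37. Acylation with retention is preferred to a Mitsunobu inversion of the axial 3β-alcohol: that alcohol is syn-axial to the C5 methyl, flanked by the C4 methyl and has two anti-periplanar hydrogens, so elimination would compete while a valuable Z-enoic acid is consumed. The forward reaction must esterify a moderately hindered secondary alcohol without isomerising the Z-enoate.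

**Side-chain acid (37 ⇒ 36 ⇒ 34 ⇒ 31 + 32).** The Z-alkene is taken back to the alkyne 36 (semi-hydrogenation), the carboxyl group to CO2 and the acetylide of ester 34, and 34 to (R)-pent-1-yn-3-ol 31 and angelic acid 32. Acylating the carbinol before the Z-alkene exists avoids any free Z-γ-hydroxy enoate, which would lactonise.

**C3 carbinol and isopropenyl group (30 ⇒ 29 ⇒ 28 ⇒ 27 ⇒ 26 ⇒ 25).** The equatorial alcohol 30 comes from ketone 29 by dissolving-metal reduction (thermodynamic control), because axial hydride delivery at C3 is blocked by the axial C5 methyl. The isopropenyl group of 29 is traced through methyl ketone 27 to the Weinreb amide of 25. Since methylmagnesium bromide and the ylide would also attack a C3 ketone, C3 is held as the 3β-carbinol (26–28) during these two steps and re-oxidised. This costs two steps against an inversion route but uses only reactions with a predictable outcome.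

**Ring A by one-carbon insertion (25 ⇒ 22 + 23).** Cutting C1–C2 and C2–C3 removes C2 and contracts ring A to the cyclopentanone 22; trimethylsilyldiazomethane 23 supplies C2. Against an aldol or Diels–Alder construction of ring A, this cut needs no functional handle at C1 or C2, which the target lacks. The forward reaction must make C1, not C4, migrate.

**Ring fusion (22 ⇒ 21 ⇒ 20).** The 10α-hydrogen is added to the enone 20 by hydrogenation. Steric approach control is unreliable here: the β face carries only the angular methyl, while the α face is the underside of ring B with the axial C8 oxygen, so a copper hydride or a heterogeneous catalyst would probably give the cis-fused product. The free 8α,9α-diol of 20 is therefore used to direct a cationic iridium catalyst to the α face, and the diol is then closed to the acetonide 22.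

**C4 methyl (20 ⇒ 19 ⇒ 17).** The methyl is introduced at the enone stage (17 → 19), where C4 is the only enolisable α-position; after saturation C1 would compete. Its configuration is not controlled there and is settled by equilibration after ring enlargement.

**Pauson–Khand reaction (17 ⇒ 15).** Cutting C10–C5, C4–C3 and C3–C1 opens both rings of 17 to the acyclic 1,7-enyne 15 and carbon monoxide. One step then makes ring B, the cyclopentenone and the quaternary C5. The forward reaction must set C5 relative to C7–C9; the all-cis tether substituents should do this through a chair-like closure.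

**Aldol (15 ⇒ 14 ⇒ 13 ⇒ 11 + 7).** The C7–C8 bond is cut to the acyl oxazolidinone 11 and the α-silyloxy ynal 7. An auxiliary-controlled syn-aldol sets C7 and C8 with high fidelity, which matters because C7 steers the Pauson–Khand closure. A simple ester enolate would leave C7 and C8 as mixtures. The amide 14 serves as a latent acetyl group.

**Fragments (7 ⇒ 6 ⇒ 5 ⇒ 4 ⇒ 3 ⇒ 1 + 2; 11 ⇒ 8 + 9).** C9 comes from (R)-glyceraldehyde acetonide 1, homologated to the alkyne 3 with the diazophosphonate 2. Protecting-group exchange and oxidation of C8 lead to 7. The imide 11 is made from acid 8 and auxiliary 9.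

## Roads not taken

**Alternative 1:** Cut C5–C10 and C6–C7 of the decalin, which leads back to the acyclic trienoate A1, an (E,E)-dienoate tethered through four carbons to a 1,1-disubstituted alkene. Heating would close rings A and B in one intramolecular Diels–Alder reaction to the trans-fused C8=C9 octalin ester A2.
- Merits: the decalin, C5 and C10 arise in one step. The C3 oxygen and C4 methyl are carried in on the tether with C3 already α. The C8=C9 alkene invites dihydroxylation from the α face, anti to the axial C5 methyl.
- Weak points: the dienophile is an unactivated 1,1-disubstituted alkene and the diene is electron-poor, so a high temperature is unavoidable. Terminally activated decatrienes of this kind tend to give trans/cis fusion mixtures. C7 emerges epimeric in A2 and must be corrected. The C3/C4 pair of A1 needs its own asymmetric construction.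
- Comparison: this road is shorter to the decalin and places the C3 oxygen correctly from the start, which the chosen plan only reaches through a redox detour. The chosen plan sets against that a reaction of known stereochemical sense for every centre: the aldol for C7/C8, a chair-ordered closure for C5 and a directed hydrogenation for C10.

**Alternative 2:** Cut C4–C5 and C1–C10, which leads to the methoxy(methyl)benzoquinone A3 and the silyloxydiene A4. A Diels–Alder reaction catalysed by TiCl2(Oi-Pr)2 with an enantiomer of 1,1'-bi-2-naphthol would give the cis-fused adduct A5.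
- Merits: ring A, the quaternary C5, the C4 methyl and a C3 oxygen equivalent come from two simple achiral partners under catalytic asymmetric control. In convergence and independence of the chiral pool this is the best of the four plans.
- Weak points: A5 has ring B at the wrong oxidation pattern. It carries a carbonyl at C6, where the target has CH2, a vinylogous ester at C8 and a ketone at C9, and it has no carbon substituent at C7. Removing the C6 oxygen next to the quaternary centre, introducing the isopropenyl group, reducing C8 and C9 stereoselectively and inverting the ring fusion at C10 each cost steps. Regio- and enantioselectivity for this particular quinone/diene pair are not assured.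
- Comparison: the chosen plan is longer at the front, but it introduces each ring-B substituent at its final oxidation level, so nothing has to be deoxygenated or transposed later.

**Alternative 3:** Cut C7–C8 of ring B, which leads to the α-benzyloxy aldehyde A6, a ring-A cyclohexane bearing a prenyl group on C5. A chelating Lewis acid (ZnBr2 or MgBr2·OEt2) would close ring B by a carbonyl-ene reaction to the homoallylic alcohol A7.
- Merits: this is the most economical treatment of the C7/C8 pair. Ring B, the C8 hydroxyl and the isopropenyl group arise together, so the amide-to-alkene sequence and the C3 redox detour of the chosen plan are not needed.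
- Weak points: A6 is itself demanding, with four contiguous stereocentres on ring A including the quaternary C5, plus the C9 centre. The closure must give the axial C8 alcohol cis to the isopropenyl group, whereas the usual chair transition state of such ene closures gives the all-equatorial trans arrangement, so everything depends on chelation overriding that preference. The benzyl ether must later be removed in the presence of three alkenes.
- Comparison: the end game of this road is better. The chosen plan sets against it a secure C8 configuration from an auxiliary-controlled aldol and an early, convergent assembly of ring B.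

Key step: step 15

## Route

Assumption: the C4 methylation in step 11 is not expected to be face-selective, so compounds 19–22 and 24 are carried as C4 epimer pairs (C4 left undefined in their SMILES) and step 15 converges both on the 4β epimer.

Assumption: (R)-pent-1-yn-3-ol (31) is taken as a purchasable chiral building block.

Naming: bicyclic intermediates use eremophilane numbering; β is the face of the C5 methyl. Unless stated otherwise they have 5β-CH3, a 7α side chain and 8α,9α oxygens; from 21 on they have 10α-H, and from 25 on 4β-CH3.

Step 1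
Reactants: 1 (R)-2,2-dimethyl-1,3-dioxolane-4-carbaldehyde; 2 dimethyl (1-diazo-2-oxopropyl)phosphonate
Product: 3 (S)-4-ethynyl-2,2-dimethyl-1,3-dioxolane
Conditions: K2CO3, MeOH, 0 → 23 °C
Reagents that add atoms: none
Why: Ohira–Bestmann homologation; the diazophosphonate anion released by methanolysis turns the aldehyde into the terminal alkyne under conditions mild enough for this α-alkoxy aldehyde, so the future C9 centre is carried over (the descriptor becomes S only through the priority rules).

Step 2
Reactants: 3 (S)-4-ethynyl-2,2-dimethyl-1,3-dioxolane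
Product: 4 (S)-but-3-yne-1,2-diol
Conditions: Dowex 50W (H+ form), MeOH, 23 °C
Reagents that add atoms: none
Why: Acid-catalysed transketalisation to methanol; the stereocentre is not involved and the volatile ketal by-product leaves on evaporation.

Step 3
Reactants: 4 (S)-but-3-yne-1,2-diol
Product: 5 (S)-1,2-bis(tert-butyldimethylsilyloxy)but-3-yne
Conditions: TBSCl, imidazole, DMF, 23 °C
Reagents that add atoms: tert-butyldimethylsilyl chloride, CC(C)(C)[Si](C)(C)Cl
Why: Standard silylation of both hydroxyl groups.

Step 4
Reactants: 5 (S)-1,2-bis(tert-butyldimethylsilyloxy)but-3-yne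
Product: 6 (S)-2-(tert-butyldimethylsilyloxy)but-3-yn-1-ol
Conditions: HF·pyridine, pyridine, THF, 0 °C
Reagents that add atoms: none
Why: Selective cleavage of the less hindered primary silyl ether with buffered HF, the usual way to a 1,2-diol protected only at the secondary oxygen.

Step 5
Reactants: 6 (S)-2-(tert-butyldimethylsilyloxy)but-3-yn-1-ol
Product: 7 (S)-2-(tert-butyldimethylsilyloxy)but-3-ynal
Conditions: Dess–Martin periodinane, NaHCO3, CH2Cl2, 0 °C; used crude at once
Reagents that add atoms: none
Why: Dess–Martin oxidation under buffered, amine-free conditions; this is chosen because the α-hydrogen of 7 is both propargylic and α to the carbonyl and would be endangered by the base of a Swern-type oxidation.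

Step 6
Reactants: 8 4-methylpent-4-enoic acid; 9 (R)-4-benzyloxazolidin-2-one
Product: 11 (R)-4-benzyl-3-(4-methylpent-4-enoyl)oxazolidin-2-one, via mixed pivalic anhydride 10 (not isolated)
Conditions: PivCl, Et3N, THF, −20 °C; then 9, LiCl, −20 → 23 °C
Reagents that add atoms: none
Why: N-Acylation of the oxazolidinone through the mixed pivalic anhydride in the LiCl-assisted variant, which needs no strong base.

Step 7
Reactants: 11 (R)-4-benzyl-3-(4-methylpent-4-enoyl)oxazolidin-2-one; 7 (S)-2-(tert-butyldimethylsilyloxy)but-3-ynal
Product: 13 (R)-4-benzyl-3-[(2R,3R,4S)-4-(tert-butyldimethylsilyloxy)-3-hydroxy-2-(2-methylallyl)hex-5-ynoyl]oxazolidin-2-one, via Z-dibutylboron enolate 12 (not isolated)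
Conditions: Bu2BOTf, i-Pr2NEt, CH2Cl2, −78 → 0 °C; then 7, −78 → −20 °C; pH 7 buffer, MeOH, H2O2, 0 °C
Reagents that add atoms: none
Why: Evans syn-aldol reaction; the (R)-auxiliary fixes C7 and C8 (2,3-syn) through the chair transition state of the Z-boron enolate, and the polar (Cornforth/Felkin) preference of the α-silyloxy aldehyde for the 3,4-anti adduct points the same way, so the pairing is matched.

Step 8
Reactants: 13 aldol adduct
Product: 14 (2R,3R,4S)-4-(tert-butyldimethylsilyloxy)-3-hydroxy-N-methoxy-N-methyl-2-(2-methylallyl)hex-5-ynamide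
Conditions: MeNHOMe·HCl, AlMe3, CH2Cl2, −20 → 0 °C
Reagents that add atoms: N,O-dimethylhydroxylamine hydrochloride, CNOC.Cl
Why: Aluminium amide transamination of the aldol adduct, assisted by the free β-hydroxyl, gives the Weinreb amide (a latent acetyl group) and returns auxiliary 9.

Step 9
Reactants: 14 hydroxy Weinreb amide
Product: 15 (2R,3R,4S)-3,4-bis(tert-butyldimethylsilyloxy)-N-methoxy-N-methyl-2-(2-methylallyl)hex-5-ynamide
Conditions: TBSOTf, 2,6-lutidine, CH2Cl2, −78 → 0 °C
Reagents that add atoms: tert-butyldimethylsilyl triflate, CC(C)(C)[Si](C)(C)OS(=O)(=O)C(F)(F)F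
Why: Silylation of the hindered secondary alcohol with the silyl triflate; both future diol oxygens are now inert to the enolate chemistry of step 11, and no γ-hydroxy amide that could lactonise is ever exposed in the open chain.

Step 10
Reactants: 15 bis-silyl enyne
Product: 17 bicyclic enone [C3=O; C1=C10; C4H2; 5β-CH3; 7α-CON(OMe)Me; 8α,9α-bis(OTBS); C2 absent], via alkyne–Co2(CO)6 complex 16 (not isolated)
Conditions: Co2(CO)8, CH2Cl2, 23 °C; then N-methylmorpholine N-oxide, 0 → 23 °C
Reagents that add atoms: dicobalt octacarbonyl Co2(CO)8 (supplies the C3 carbonyl), O=C=[Co](=C=O)(=C=O)(=C=O)[Co](=C=O)(=C=O)(=C=O)=C=O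
Why: Intramolecular Pauson–Khand reaction of a 1,7-enyne forms C10–C5, C4–C3 and C3–C1, closing ring B and the cyclopentenone. The angular methyl has to be axial on the new six-membered ring, and only the chair with the C7 amide and C9 silyloxy group equatorial avoids 1,3-diaxial contact with it, which should place the methyl β.

Step 11
Reactants: 17 bicyclic enone
Product: 19 4-methyl enone [as 17 with C4H–CH3; C4 epimers], via lithium dienolate 18 (not isolated)
Conditions: LiN(i-Pr)2 (1.05 equiv), THF, −78 °C; then MeI, −78 → −40 °C
Reagents that add atoms: iodomethane, CI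
Why: Kinetic α′-deprotonation of the cyclopentenone gives the cross-conjugated enolate at C4, the only enolisable α-position at this stage, and C-methylation there installs the secondary methyl. No dependable facial bias is expected next to the quaternary C5, so C4 is settled in step 15.

Step 12
Reactants: 19 4-methyl enone
Product: 20 diol enone [C3=O; C1=C10; 8α-OH; 9α-OH; 7α-CON(OMe)Me; C4 epimers]
Conditions: HF·pyridine, THF, 0 → 23 °C
Reagents that add atoms: none
Why: Acidic fluoride removes both secondary silyl ethers without the basic conditions that could isomerise a γ-hydroxy enone; in the locked ring the equatorial C9 hydroxyl cannot reach the equatorial amide, so no lactone forms.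

Step 13
Reactants: 20 diol enone
Product: 21 trans-hydrindanone diol [C3=O; C1H2; 10α-H; 8α-OH; 9α-OH; 7α-CON(OMe)Me; C4 epimers]
Conditions: H2 (1 atm), [Ir(cod)(PCy3)(py)]PF6 (10 mol %), CH2Cl2, 23 °C
Reagents that add atoms: none
Why: Hydroxyl-directed homogeneous hydrogenation; iridium bound to the axial 8α-hydroxyl (homoallylic) and the 9α-hydroxyl (allylic) delivers hydrogen to the α face of C1=C10, setting the 10α-hydrogen and hence the trans ring fusion that steric approach control would not secure.

Step 14
Reactants: 21 trans-hydrindanone diol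
Product: 22 8α,9α-isopropylidenedioxy-N-methoxy-N-methyl-3-oxo-2,12,13-trinoreremophilan-11-amide [cyclopentanone; C1 bonded to C3; C4 epimers]
Conditions: 2-methoxypropene, pyridinium p-toluenesulfonate (cat.), CH2Cl2, 0 °C
Reagents that add atoms: 2-methoxypropene, COC(C)=C
Why: Acetonide formation on the cis (axial/equatorial) diol; the small cyclic ketal tolerates the base, hydride, organomagnesium, ylide and dissolving-metal steps ahead and is removed at the end with mild acid.

Step 15
Reactants: 22 cyclopentanone acetonide; 23 trimethylsilyldiazomethane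
Product: 25 8α,9α-isopropylidenedioxy-N-methoxy-N-methyl-3-oxo-12,13-dinoreremophilan-11-amide, via 2-trimethylsilyl ketone 24 (not isolated)
Conditions: BF3·OEt2, CH2Cl2, −78 → −40 °C; then K2CO3, MeOH, 23 °C
Reagents that add atoms: none
Why: The nucleophilic diazo carbon adds to the BF3-activated C3 carbonyl, and in the resulting β-oxido diazonium ion the ring bond anti to the departing N2 shifts to the new carbon as nitrogen is lost. The closest known reaction type is the Lewis-acid-promoted homologation of cycloalkanones with Me3SiCHN2, a Tiffeneau–Demjanov-type ring enlargement. Ring A is closed not by a cyclisation but by a 1,2-alkyl shift that enlarges the cyclopentanone by one carbon: C2–C3 forms in the addition and C1–C2 in the migration. The step needs migration of C1 and not of C4; C1 is a methylene whereas C4 is a tertiary carbon wedged against the quaternary C5, so the silyl-bearing carbon can align with and accept C1 far more easily, as is general for α-branched ketones under these conditions. The silyl group left on C2 (24) shields the new cyclohexanone from a second insertion and is cleaved by K2CO3/MeOH. The same basic methanol equilibrates C4 through the C3–C4 enolate, which is reprotonated axially from the α face, towards the 4β epimer with its methyl equatorial; this is the only stereochemical event, and C5, C7, C8, C9 and C10 are untouched. Low temperature and a limited excess of BF3·OEt2 are used to spare the acetonide.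

Step 16
Reactants: 25 decalone Weinreb amide
Product: 26 3β-hydroxy-8α,9α-isopropylidenedioxy-N-methoxy-N-methyl-12,13-dinoreremophilan-11-amide
Conditions: LiBH(s-Bu)3, THF, −78 °C
Reagents that add atoms: none
Why: The bulky borohydride attacks the C3 ketone equatorially (the axial path is also blocked by the axial C5 methyl) and should give the axial 3β-alcohol as one epimer; this carbinol only masks C3 during steps 17 and 18, and the Weinreb amide is not reduced at −78 °C.

Step 17
Reactants: 26 3β-hydroxy Weinreb amide
Product: 27 3β-hydroxy-8α,9α-isopropylidenedioxy-13-noreremophilan-11-one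
Conditions: MeMgBr (4 equiv), THF, 0 °C
Reagents that add atoms: methylmagnesium bromide, C[Mg]Br
Why: Weinreb ketone synthesis; the chelated tetrahedral adduct stops the addition at the ketone stage, and the free hydroxyl merely consumes one equivalent of reagent. The acetyl group stays equatorial (α) at C7, which is also the thermodynamic arrangement.

Step 18
Reactants: 27 methyl ketone
Product: 28 8α,9α-isopropylidenedioxyeremophil-11-en-3β-ol
Conditions: Ph3PCH3Br, KOt-Bu, THF, 0 °C; then 27, 0 → 23 °C
Reagents that add atoms: methyltriphenylphosphonium bromide, C[P+](c1ccccc1)(c1ccccc1)c1ccccc1.[Br-]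
Why: Wittig methylenation of the methyl ketone completes the isopropenyl group. The ylide is used cold and in excess (one equivalent is taken by the hydroxyl) so that olefination outruns enolisation towards C7, from where the anti-periplanar C8 oxygen could be eliminated.

Step 19
Reactants: 28 isopropenyl 3β-alcohol
Product: 29 8α,9α-isopropylidenedioxyeremophil-11-en-3-one
Conditions: Dess–Martin periodinane, NaHCO3, CH2Cl2, 23 °C
Reagents that add atoms: none
Why: Dess–Martin oxidation returns the C3 ketone; the hindered axial alcohol is oxidised readily, and the alkene and acetonide are inert.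

Step 20
Reactants: 29 isopropenyl ketone
Product: 30 8α,9α-isopropylidenedioxyeremophil-11-en-3α-ol
Conditions: Li, NH3 (l), THF, MeOH, −78 °C
Reagents that add atoms: none
Why: Dissolving-metal reduction of the ketone runs under thermodynamic control and should give the equatorial 3α-alcohol (3R), which hydride reagents cannot reach because axial delivery is blocked by the C5 methyl. The isolated 1,1-disubstituted alkene and the acetonide are not reduced.

Step 21
Reactants: 31 (R)-pent-1-yn-3-ol; 32 angelic acid [(Z)-2-methylbut-2-enoic acid]
Product: 34 (R)-pent-1-yn-3-yl (Z)-2-methylbut-2-enoate, via angelic 2,4,6-trichlorobenzoic anhydride 33 (not isolated)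
Conditions: 2,4,6-trichlorobenzoyl chloride, Et3N, toluene, 23 °C; then 31, 75 °C
Reagents that add atoms: none
Why: Esterification through the mixed 2,4,6-trichlorobenzoic anhydride without a nucleophilic amine catalyst, the conditions under which angelates form without drifting to the tiglate; the carbinol centre is not involved.

Step 22
Reactants: 34 (R)-pent-1-yn-3-yl angelate
Product: 36 (R)-4-[(Z)-2-methylbut-2-enoyloxy]hex-2-ynoic acid, via lithium acetylide 35 (not isolated)
Conditions: LiN(i-Pr)2 (1.0 equiv), THF, −78 °C; then CO2 (g), −78 °C; 1 M HCl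
Reagents that add atoms: carbon dioxide, O=C=O
Why: Deprotonation of the terminal alkyne, by far the most acidic site (the angelate has no α-hydrogen), followed by carboxylation of the lithium acetylide. Everything is kept at −78 °C so that the acetylide does not attack the hindered enoate.

Step 23
Reactants: 36 ynoic acid
Product: 37 (R,Z)-4-[(Z)-2-methylbut-2-enoyloxy]hex-2-enoic acid
Conditions: H2 (1 atm), Pd/CaCO3 poisoned with Pb(OAc)2, quinoline, EtOAc, 23 °C
Reagents that add atoms: none
Why: Lindlar semi-hydrogenation gives the Z-enoic acid by syn addition of hydrogen. The trisubstituted, conjugated angelate alkene is not reduced, and with the γ-oxygen acylated the Z-acid cannot close to a butenolide.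

Step 24
Reactants: 37 Z-enoic acid; 30 3α-alcohol
Product: 39 3α-{(2Z,4R)-4-[(Z)-2-methylbut-2-enoyloxy]hex-2-enoyloxy}-8α,9α-isopropylidenedioxyeremophil-11-ene, via mixed 2,4,6-trichlorobenzoic anhydride 38 (not isolated)
Conditions: 2,4,6-trichlorobenzoyl chloride, Et3N, toluene, 0 °C; then 30, DMAP, 0 → 23 °C
Reagents that add atoms: none
Why: Yamaguchi esterification of the equatorial 3α-alcohol with retention at C3; low temperature and short reaction time limit reversible conjugate addition of DMAP to the activated Z-enoyl group.

Step 25
Reactants: 39 ester acetonide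
Product: 40 CNP0382739.1, 3α-{(2Z,4R)-4-[(Z)-2-methylbut-2-enoyloxy]hex-2-enoyloxy}eremophil-11-ene-8α,9α-diol
Conditions: AcOH/H2O (4:1), THF, 45 °C
Reagents that add atoms: none
Why: Mild acid hydrolysis of the acetonide; these conditions leave both esters, the Z-alkene and the isopropenyl group alone.

## Compound list

1 | (R)-2,2-dimethyl-1,3-dioxolane-4-carbaldehyde | O=C[C@H]1COC(C)(C)O1 | starting material
2 | dimethyl (1-diazo-2-oxopropyl)phosphonate | CC(=O)C(=[N+]=[N-])P(=O)(OC)OC | starting material
3 | (S)-4-ethynyl-2,2-dimethyl-1,3-dioxolane | C#C[C@H]1COC(C)(C)O1 | intermediate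
4 | (S)-but-3-yne-1,2-diol | OC[C@@H](O)C#C | intermediate
5 | (S)-1,2-bis(tert-butyldimethylsilyloxy)but-3-yne | CC(C)(C)[Si](C)(C)OC[C@@H](O[Si](C)(C)C(C)(C)C)C#C | intermediate
6 | (S)-2-(tert-butyldimethylsilyloxy)but-3-yn-1-ol | OC[C@@H](O[Si](C)(C)C(C)(C)C)C#C | intermediate
7 | (S)-2-(tert-butyldimethylsilyloxy)but-3-ynal | O=C[C@@H](O[Si](C)(C)C(C)(C)C)C#C | intermediate
8 | 4-methylpent-4-enoic acid | C=C(C)CCC(=O)O | starting material
9 | (R)-4-benzyloxazolidin-2-one | O=C1N[C@H](Cc2ccccc2)CO1 | starting material
10 | 4-methylpent-4-enoic pivalic anhydride | C=C(C)CCC(=O)OC(=O)C(C)(C)C | intermediate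
11 | (R)-4-benzyl-3-(4-methylpent-4-enoyl)oxazolidin-2-one | C=C(C)CCC(=O)N1[C@H](Cc2ccccc2)COC1=O | intermediate
12 | (Z)-dibutylboron enolate of 11 | CCCCB(CCCC)O/C(=C\CC(C)=C)N1[C@H](Cc2ccccc2)COC1=O | intermediate
13 | (R)-4-benzyl-3-[(2R,3R,4S)-4-(tert-butyldimethylsilyloxy)-3-hydroxy-2-(2-methylallyl)hex-5-ynoyl]oxazolidin-2-one | O=C(N1[C@H](Cc2ccccc2)COC1=O)[C@H](CC(C)=C)[C@@H](O)[C@@H](O[Si](C)(C)C(C)(C)C)C#C | intermediate
14 | (2R,3R,4S)-4-(tert-butyldimethylsilyloxy)-3-hydroxy-N-methoxy-N-methyl-2-(2-methylallyl)hex-5-ynamide | CON(C)C(=O)[C@H](CC(C)=C)[C@@H](O)[C@@H](O[Si](C)(C)C(C)(C)C)C#C | intermediate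
15 | (2R,3R,4S)-3,4-bis(tert-butyldimethylsilyloxy)-N-methoxy-N-methyl-2-(2-methylallyl)hex-5-ynamide | CON(C)C(=O)[C@H](CC(C)=C)[C@@H](O[Si](C)(C)C(C)(C)C)[C@@H](O[Si](C)(C)C(C)(C)C)C#C | intermediate
16 | hexacarbonyldicobalt complex of the alkyne of 15 | CON(C)C(=O)[C@H](CC(C)=C)[C@@H](O[Si](C)(C)C(C)(C)C)[C@@H](O[Si](C)(C)C(C)(C)C)C12[Co]3(=C=O)(=C=O)(=C=O)[Co]1(=C=O)(=C=O)(=C=O)C23 | intermediate
17 | bicyclic enone: C3 ketone, C1=C10, C4H2, 5β-methyl, 7α-CON(OMe)Me, 8α,9α-bis(tert-butyldimethylsilyloxy) | CON(C)C(=O)[C@@H]1C[C@]2(C)CC(=O)C=C2[C@H](O[Si](C)(C)C(C)(C)C)[C@@H]1O[Si](C)(C)C(C)(C)C | intermediate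
18 | lithium C3–C4 dienolate of 17 | CON(C)C(=O)[C@@H]1C[C@]2(C)C=C(O[Li])C=C2[C@H](O[Si](C)(C)C(C)(C)C)[C@@H]1O[Si](C)(C)C(C)(C)C | intermediate
19 | 4-methyl derivative of 17 (C4 epimers) | CON(C)C(=O)[C@@H]1C[C@]2(C)C(C)C(=O)C=C2[C@H](O[Si](C)(C)C(C)(C)C)[C@@H]1O[Si](C)(C)C(C)(C)C | intermediate
20 | 8α,9α-diol enone (C4 epimers) | CON(C)C(=O)[C@@H]1C[C@]2(C)C(C)C(=O)C=C2[C@H](O)[C@@H]1O | intermediate
21 | trans-hydrindanone 8α,9α-diol, 10α-H (C4 epimers) | CON(C)C(=O)[C@@H]1C[C@]2(C)C(C)C(=O)C[C@H]2[C@H](O)[C@@H]1O | intermediate
22 | 8α,9α-isopropylidenedioxy-N-methoxy-N-methyl-3-oxo-2,12,13-trinoreremophilan-11-amide (C4 epimers) | CON(C)C(=O)[C@@H]1C[C@]2(C)C(C)C(=O)C[C@H]2[C@H](OC3(C)C)[C@@H]1O3 | intermediate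
23 | trimethylsilyldiazomethane | C[Si](C)(C)C=[N+]=[N-] | starting material
24 | 2-trimethylsilyl derivative of 25 (C2 and C4 undefined) | CON(C)C(=O)[C@@H]1C[C@]2(C)C(C)C(=O)C([Si](C)(C)C)C[C@H]2[C@H](OC3(C)C)[C@@H]1O3 | intermediate
25 | 8α,9α-isopropylidenedioxy-N-methoxy-N-methyl-3-oxo-12,13-dinoreremophilan-11-amide | CON(C)C(=O)[C@@H]1C[C@]2(C)[C@@H](C)C(=O)CC[C@H]2[C@H](OC3(C)C)[C@@H]1O3 | intermediate
26 | 3β-hydroxy-8α,9α-isopropylidenedioxy-N-methoxy-N-methyl-12,13-dinoreremophilan-11-amide | CON(C)C(=O)[C@@H]1C[C@]2(C)[C@@H](C)[C@@H](O)CC[C@H]2[C@H](OC3(C)C)[C@@H]1O3 | intermediate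
27 | 3β-hydroxy-8α,9α-isopropylidenedioxy-13-noreremophilan-11-one | CC(=O)[C@@H]1C[C@]2(C)[C@@H](C)[C@@H](O)CC[C@H]2[C@H](OC3(C)C)[C@@H]1O3 | intermediate
28 | 8α,9α-isopropylidenedioxyeremophil-11-en-3β-ol | C=C(C)[C@@H]1C[C@]2(C)[C@@H](C)[C@@H](O)CC[C@H]2[C@H](OC3(C)C)[C@@H]1O3 | intermediate
29 | 8α,9α-isopropylidenedioxyeremophil-11-en-3-one | C=C(C)[C@@H]1C[C@]2(C)[C@@H](C)C(=O)CC[C@H]2[C@H](OC3(C)C)[C@@H]1O3 | intermediate
30 | 8α,9α-isopropylidenedioxyeremophil-11-en-3α-ol | C=C(C)[C@@H]1C[C@]2(C)[C@@H](C)[C@H](O)CC[C@H]2[C@H](OC3(C)C)[C@@H]1O3 | intermediate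
31 | (R)-pent-1-yn-3-ol | C#C[C@@H](CC)O | starting material
32 | angelic acid, (Z)-2-methylbut-2-enoic acid | O=C(O)/C(C)=C\C | starting material
33 | angelic 2,4,6-trichlorobenzoic anhydride | O=C(OC(=O)c1c(Cl)cc(Cl)cc1Cl)/C(C)=C\C | intermediate
34 | (R)-pent-1-yn-3-yl (Z)-2-methylbut-2-enoate | C#C[C@@H](CC)OC(=O)/C(C)=C\C | intermediate
35 | lithium acetylide of 34 | [Li]C#C[C@@H](CC)OC(=O)/C(C)=C\C | intermediate
36 | (R)-4-[(Z)-2-methylbut-2-enoyloxy]hex-2-ynoic acid | OC(=O)C#C[C@@H](CC)OC(=O)/C(C)=C\C | intermediate
37 | (R,Z)-4-[(Z)-2-methylbut-2-enoyloxy]hex-2-enoic acid | OC(=O)/C=C\[C@@H](CC)OC(=O)/C(C)=C\C | intermediate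
38 | mixed anhydride of 37 with 2,4,6-trichlorobenzoic acid | O=C(OC(=O)c1c(Cl)cc(Cl)cc1Cl)/C=C\[C@@H](CC)OC(=O)/C(C)=C\C | intermediate
39 | 3α-{(2Z,4R)-4-[(Z)-2-methylbut-2-enoyloxy]hex-2-enoyloxy}-8α,9α-isopropylidenedioxyeremophil-11-ene | C=C(C)[C@@H]1C[C@]2(C)[C@@H](C)[C@H](OC(=O)/C=C\[C@@H](CC)OC(=O)/C(C)=C\C)CC[C@H]2[C@H](OC3(C)C)[C@@H]1O3 | intermediate
40 | CNP0382739.1, 3α-{(2Z,4R)-4-[(Z)-2-methylbut-2-enoyloxy]hex-2-enoyloxy}eremophil-11-ene-8α,9α-diol | C=C(C)[C@@H]1C[C@]2(C)[C@@H](C)[C@H](OC(=O)/C=C\[C@@H](CC)OC(=O)/C(C)=C\C)CC[C@H]2[C@H](O)[C@@H]1O | target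

## Step count and least certain steps

Total: 25 steps. Longest linear sequence: 21 steps (steps 1–5, 7–20, 24, 25). Step 6 is a one-step branch (imide 11) and steps 21–23 a three-step branch (acid 37).

**Step 15 (key step).** The most likely failures are partial migration of C4 instead of C1, Lewis-acid opening of the acetonide, and incomplete conversion if BF3 is held by the amide. The fallback fixes the regiochemistry by the enolate that is formed, not by migratory aptitude, and uses no strong Lewis acid. It sets out from 22. Kinetic enolisation towards C1 (LiN(i-Pr)2, Me3SiCl, −78 °C) gives the trimethylsilyl enol ether F1. Simmons–Smith cyclopropanation (Et2Zn, CH2I2) gives the siloxycyclopropane F2. FeCl3 in DMF opens the internal cyclopropane bond to the ring-enlarged β-chloro ketone F3, which loses HCl with NaOAc to give the C1=C2 enone F4. Hydrogenation over Pd/C and K2CO3/MeOH equilibration of C4 return to the route at 25. The same two bonds (C1–C2, C2–C3) are formed.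

**Step 7 (with the aldehyde from step 5).** The aldehyde 7 may enolise before or during the aldol, which would scramble C9 or isomerise the ynal to an allenal. The fallback avoids any α-alkoxy ynal. It sets out from 11, whose boron enolate 12 is combined with the robust aldehyde 1 to give the syn-aldol adduct F5. Transamination as in step 8 gives the Weinreb amide F6, and silylation (TBSOTf) gives the silyl ether F7. H5IO6 in EtOAc cleaves the terminal acetonide and the resulting glycol in one operation to the α-silyloxy aldehyde F8. Ethynylmagnesium bromide at −78 °C adds in the Felkin–Anh sense to give the anti propargylic alcohol F9, and TBSOTf then returns to the route at 15. C9 is set here by substrate control instead of the chiral pool.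

**Step 10.** Alkene insertion may be slow for a 1,7-enyne with a 1,1-disubstituted alkene, so decomplexation or alkyne oligomerisation could take over, and facial control at C5 would erode if the tether does not adopt the chair. The fallback ties the two oxygens into a cis-dioxolane that holds alkyne and alkene chain on the same side. It sets out from 14. Buffered fluoride (Bu4NF/AcOH, 0 °C) gives the diol F10, which is trapped at once with 2-methoxypropene/pyridinium p-toluenesulfonate as the acetonide enyne F11. The Pauson–Khand reaction as in step 10 gives the acetonide enone F12, and methylation as in step 11 gives the 4-methyl acetonide enone F13. Aqueous acetic acid then returns to the route at 20.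

**Step 13.** The iridium catalyst may deactivate before the hindered, electron-poor trisubstituted alkene is reduced, or some hydrogen may arrive from the undirected face. The fallback changes the substrate class from an enone to an electron-rich allylic alcohol. It sets out from 20. Luche reduction (NaBH4, CeCl3·7H2O, MeOH, −78 °C) gives the allylic alcohol F14. Directed hydrogenation with the same iridium complex gives the saturated triol F15, and 2-methoxypropene gives the acetonide alcohol F16. Dess–Martin oxidation returns to the route at 22.

**Step 22.** The amide base or the acetylide may attack the angelate, or γ-deprotonation may isomerise it to the tiglate. The fallback introduces the carboxyl group before the angelate. It sets out from 31. Silylation (TBSCl, imidazole) gives the silyl ether F17. Lithiation (n-BuLi, −78 °C) and trapping with Boc2O gives the tert-butyl ynoate F18, and HF·pyridine gives the hydroxy ynoate F19. Acylation with the preformed anhydride 33 gives the angelate F20, and CF3CO2H returns to the route at 36.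

**Step 24.** The Z-enoyl unit may isomerise to E through reversible conjugate addition of DMAP to the activated acyl group. The fallback couples at the alkyne oxidation level, where there is no geometry to lose. It sets out from 30 and 36, which are joined with dicyclohexylcarbodiimide and catalytic DMAP at −20 °C to give the ynoate ester F21. Lindlar semi-hydrogenation (Pd/CaCO3 poisoned with Pb(OAc)2, quinoline), stopped after one equivalent of hydrogen to spare the isopropenyl group, returns to the route at 39.

## Further compounds

F1 | step 15 | C1=C3 trimethylsilyl enol ether of 22 | CON(C)C(=O)[C@@H]1C[C@]2(C)C(C)C(O[Si](C)(C)C)=C[C@H]2[C@H](OC3(C)C)[C@@H]1O3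
F2 | step 15 | siloxycyclopropane from F1 (CH2 bridging C1 and C3) | CON(C)C(=O)[C@@H]1C[C@]2(C)C(C)C3(O[Si](C)(C)C)CC3[C@H]2[C@H](OC4(C)C)[C@@H]1O4
F3 | step 15 | ring-enlarged 1-chloro-3-ketone | CON(C)C(=O)[C@@H]1C[C@]2(C)C(C)C(=O)CC(Cl)[C@H]2[C@H](OC3(C)C)[C@@H]1O3
F4 | step 15 | ring-enlarged C1=C2 enone | CON(C)C(=O)[C@@H]1C[C@]2(C)C(C)C(=O)C=C[C@H]2[C@H](OC3(C)C)[C@@H]1O3
F5 | step 7 | syn-aldol adduct of 11 with aldehyde 1 | O=C(N1[C@H](Cc2ccccc2)COC1=O)[C@H](CC(C)=C)[C@@H](O)[C@H]1COC(C)(C)O1
F6 | step 7 | Weinreb amide from F5 | CON(C)C(=O)[C@H](CC(C)=C)[C@@H](O)[C@H]1COC(C)(C)O1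
F7 | step 7 | tert-butyldimethylsilyl ether of F6 | CON(C)C(=O)[C@H](CC(C)=C)[C@@H](O[Si](C)(C)C(C)(C)C)[C@H]1COC(C)(C)O1
F8 | step 7 | α-silyloxy aldehyde from F7 | CON(C)C(=O)[C@H](CC(C)=C)[C@@H](O[Si](C)(C)C(C)(C)C)C=O
F9 | step 7 | anti propargylic alcohol from F8 | CON(C)C(=O)[C@H](CC(C)=C)[C@@H](O[Si](C)(C)C(C)(C)C)[C@@H](O)C#C
F10 | step 10 | (2R,3R,4S)-3,4-dihydroxy-N-methoxy-N-methyl-2-(2-methylallyl)hex-5-ynamide | CON(C)C(=O)[C@H](CC(C)=C)[C@@H](O)[C@@H](O)C#C
F11 | step 10 | 3,4-acetonide of F10 | CON(C)C(=O)[C@H](CC(C)=C)[C@@H](OC1(C)C)[C@@H](O1)C#C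
F12 | step 10 | 8α,9α-acetonide analogue of enone 17 | CON(C)C(=O)[C@@H]1C[C@]2(C)CC(=O)C=C2[C@H](OC3(C)C)[C@@H]1O3
F13 | step 10 | 4-methyl derivative of F12 (C4 epimers) | CON(C)C(=O)[C@@H]1C[C@]2(C)C(C)C(=O)C=C2[C@H](OC3(C)C)[C@@H]1O3
F14 | step 13 | allylic alcohol from 20 (C3 carbinol, C3 and C4 undefined) | CON(C)C(=O)[C@@H]1C[C@]2(C)C(C)C(O)C=C2[C@H](O)[C@@H]1O
F15 | step 13 | saturated triol, 10α-H | CON(C)C(=O)[C@@H]1C[C@]2(C)C(C)C(O)C[C@H]2[C@H](O)[C@@H]1O
F16 | step 13 | 8α,9α-acetonide of F15 | CON(C)C(=O)[C@@H]1C[C@]2(C)C(C)C(O)C[C@H]2[C@H](OC3(C)C)[C@@H]1O3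
F17 | step 22 | (R)-tert-butyldimethyl(pent-1-yn-3-yloxy)silane | C#C[C@@H](CC)O[Si](C)(C)C(C)(C)C
F18 | step 22 | tert-butyl (R)-4-(tert-butyldimethylsilyloxy)hex-2-ynoate | CC(C)(C)OC(=O)C#C[C@@H](CC)O[Si](C)(C)C(C)(C)C
F19 | step 22 | tert-butyl (R)-4-hydroxyhex-2-ynoate | CC(C)(C)OC(=O)C#C[C@@H](CC)O
F20 | step 22 | tert-butyl (R)-4-[(Z)-2-methylbut-2-enoyloxy]hex-2-ynoate | CC(C)(C)OC(=O)C#C[C@@H](CC)OC(=O)/C(C)=C\C
F21 | step 24 | 3α-ynoate ester of 30 with acid 36 | C=C(C)[C@@H]1C[C@]2(C)[C@@H](C)[C@H](OC(=O)C#C[C@@H](CC)OC(=O)/C(C)=C\C)CC[C@H]2[C@H](OC3(C)C)[C@@H]1O3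
A1 | alternative 1 | ethyl (2E,4E,8R,9R)-8-(tert-butyldimethylsilyloxy)-9,10-dimethylundeca-2,4,10-trienoate | CCOC(=O)/C=C/C=C/CC[C@@H](O[Si](C)(C)C(C)(C)C)[C@H](C)C(C)=C
A2 | alternative 1 | trans-fused C8=C9 octalin ethyl ester, 3α-silyloxy, 4β,5β-dimethyl, C7 epimeric | CCOC(=O)[C@H]1C[C@]2(C)[C@@H](C)[C@H](O[Si](C)(C)C(C)(C)C)CC[C@H]2C=C1
A3 | alternative 2 | 2-methoxy-5-methyl-1,4-benzoquinone | COC1=CC(=O)C(C)=CC1=O
A4 | alternative 2 | (Z)-3-(trimethylsilyloxy)penta-1,3-diene | C=C/C(O[Si](C)(C)C)=C/C
A5 | alternative 2 | cis-fused quinone Diels–Alder adduct | COC1=CC(=O)[C@]2(C)[C@H](C)C(O[Si](C)(C)C)=CC[C@@H]2C1=O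
A6 | alternative 3 | α-benzyloxy aldehyde on ring A with C5 prenyl group | CC(C)=CC[C@]1(C)[C@@H](C)[C@H](O[Si](C)(C)C(C)(C)C)CC[C@H]1[C@H](OCc1ccccc1)C=O
A7 | alternative 3 | 9α-benzyloxy-3α-(tert-butyldimethylsilyloxy)eremophil-11-en-8α-ol | C=C(C)[C@@H]1C[C@]2(C)[C@@H](C)[C@H](O[Si](C)(C)C(C)(C)C)CC[C@H]2[C@H](OCc3ccccc3)[C@@H]1O
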